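**Retrosynthetic overview**

- Feature: in the 2H-chromene (O1, C2, C3=C4, C4a, C5–C8, C8a) the pyran oxygen sits on C8a and a methyl group on the neighbouring benzene carbon C8. A C8=C8a aryne accepts exactly this ortho pair, the oxygen as nucleophile at C8a and the carbon electrophile at C8.
- The target is unmasked from its triisopropylsilyl ether. That ether is cut at O1–C8a and C8–CH3 together, giving a Z-configured aryl-allylic tertiary alcohol (Cl on C8a, H on C8) plus iodomethane. The pyran ring is the only ring formed; the benzene ring is bought.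
- The Z-alkene comes from an alkyne by semi-hydrogenation. The alkyne comes from Sonogashira coupling (bond C4–C4a) of a 3-bromo-4-chloro-2-methylphenyl silyl ether with the (3S)-tertiary propargylic alcohol.
- The alkynol comes from (E)-phytol: asymmetric epoxidation fixes the carbinol carbon (later C2), followed by the epoxy chloride and base-induced fragmentation. The arene comes from 3-bromo-2-methylphenol by para-chlorination and silylation.

Key step: step 8

Remark: the target SMILES is read as 2S at the chromene carbon with a (4R,8R) side chain; isomerically pure (E)-phytol is assumed, because the Z isomer would give the C2 epimer under the same tartrate.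

**Route**

Step 1
Reactants: 1 3-bromo-2-methylphenol
Product: 2 3-bromo-4-chloro-2-methylphenol
Conditions: SO2Cl2 (1.05 equiv), Ph2S (cat.), AlCl3 (cat.), CH2Cl2, 0 °C to rt
Reagents that add atoms: sulfuryl chloride, O=S(=O)(Cl)Cl
Why: Electrophilic aromatic chlorination in which the hydroxyl group directs to its free para position C4 (C2 is blocked by methyl), and the sulfide/AlCl3-modified, bulky chlorinating species should favour para over the remaining ortho position C6.

Step 2
Reactants: 2 3-bromo-4-chloro-2-methylphenol
Product: 3 (3-bromo-4-chloro-2-methylphenoxy)triisopropylsilane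
Conditions: TIPSCl, imidazole, DMF, rt
Reagents that add atoms: chlorotriisopropylsilane, CC(C)[Si](Cl)(C(C)C)C(C)C
Why: Imidazole-promoted O-silylation of a phenol; the triisopropylsilyl ether is chosen because it withstands lithium amides, does not direct ortho-lithiation and is too bulky for anionic O-to-C silyl migration.

Step 3
Reactants: 4 (E,7R,11R)-phytol
Product: 5 [(2S,3S)-3-methyl-3-[(4R,8R)-4,8,12-trimethyltridecyl]oxiran-2-yl]methanol
Conditions: Ti(OiPr)4 (10 mol %), L-(+)-diethyl tartrate (12 mol %), t-BuOOH (2 equiv), 4 Å MS, CH2Cl2, −20 °C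
Reagents that add atoms: tert-butyl hydroperoxide, CC(C)(C)OO
Why: Katsuki–Sharpless asymmetric epoxidation, in which the titanium–L-(+)-tartrate complex delivers oxygen to the enantioface of the E-trisubstituted allylic alcohol that gives the (2S,3S)-epoxide, so the quaternary carbon (later C2 of the chromene) is set S by reagent control, as for geraniol-type substrates.

Step 4
Reactants: 5 [(2S,3S)-3-methyl-3-[(4R,8R)-4,8,12-trimethyltridecyl]oxiran-2-yl]methanol
Product: 6 (2R,3S)-2-(chloromethyl)-3-methyl-3-[(4R,8R)-4,8,12-trimethyltridecyl]oxirane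
Conditions: PPh3, CCl4, NaHCO3, reflux
Reagents that add atoms: carbon tetrachloride, ClC(Cl)(Cl)Cl
Why: Appel chlorination of the primary alcohol under buffered, near-neutral conditions, an SN2 displacement at the CH2 group that leaves both epoxide carbons untouched (the descriptor at the CH carbon changes to R only through the new CIP priority of CH2Cl).

Step 5
Reactants: 6 (2R,3S)-2-(chloromethyl)-3-methyl-3-[(4R,8R)-4,8,12-trimethyltridecyl]oxirane
Product: 8 (3S,7R,11R)-3,7,11,15-tetramethylhexadec-1-yn-3-ol, via chloroalkenyl lithium alkoxide 7 (not isolated)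
Conditions: n-BuLi (3.2 equiv), THF, −40 °C to rt; then aq. NH4Cl
Reagents that add atoms: none
Why: Base-induced fragmentation of a 2,3-epoxy chloride to a propargylic alcohol, in which deprotonation next to chlorine opens the epoxide by β-elimination to 7 and a second elimination of HCl gives the alkyne (the third equivalent of base is taken up by the acetylenic C–H); the tertiary C–O bond is never broken, so the 3S configuration is kept.

Step 6
Reactants: 3 (3-bromo-4-chloro-2-methylphenoxy)triisopropylsilane; 8 (3S,7R,11R)-3,7,11,15-tetramethylhexadec-1-yn-3-ol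
Product: 9 (3S,7R,11R)-1-[6-chloro-2-methyl-3-(triisopropylsilyloxy)phenyl]-3,7,11,15-tetramethylhexadec-1-yn-3-ol
Conditions: PdCl2(PhCN)2 (3 mol %), [HP(t-Bu)3]BF4 (6 mol %), CuI (2 mol %), i-Pr2NH, dioxane, rt to 45 °C
Reagents that add atoms: none
Why: Sonogashira coupling, in which zerovalent palladium carrying the bulky, electron-rich P(t-Bu)3 inserts into the doubly ortho-substituted C–Br bond under mild conditions while the C–Cl bond stays intact, and tertiary propargylic alcohols are standard alkyne partners.

Step 7
Reactants: 9 (3S,7R,11R)-1-[6-chloro-2-methyl-3-(triisopropylsilyloxy)phenyl]-3,7,11,15-tetramethylhexadec-1-yn-3-ol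
Product: 10 (1Z,3S,7R,11R)-1-[6-chloro-2-methyl-3-(triisopropylsilyloxy)phenyl]-3,7,11,15-tetramethylhexadec-1-en-3-ol
Conditions: H2 (1 atm, 1 equiv uptake), Pd/CaCO3 poisoned with Pb(OAc)2 (Lindlar catalyst), quinoline, EtOAc, rt
Reagents that add atoms: none
Why: Lindlar semi-hydrogenation adds H2 syn on the catalyst surface to give the Z-alkene, and the lead/quinoline poisoning should suppress over-reduction and hydrogenolysis of the aryl chloride.

Step 8
Reactants: 10 (1Z,3S,7R,11R)-1-[6-chloro-2-methyl-3-(triisopropylsilyloxy)phenyl]-3,7,11,15-tetramethylhexadec-1-en-3-ol; 11 iodomethane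
Product: 15 triisopropyl({(2S)-2,5,8-trimethyl-2-[(4R,8R)-4,8,12-trimethyltridecyl]-2H-chromen-6-yl}oxy)silane, via lithium alkoxide 12 (not isolated), via aryne alkoxide 13 (not isolated), via C8 aryllithium 14 (not isolated)
Conditions: n-BuLi (1.0 equiv), THF, −78 °C; LiTMP (3 equiv, from 2,2,6,6-tetramethylpiperidine and n-BuLi), −78 °C to rt; then MeI (10 equiv), −78 °C to rt
Reagents that add atoms: none
Why: Proposed new method: n-BuLi converts the alcohol into lithium alkoxide 12; LiTMP then removes H8, the only ring hydrogen ortho to chlorine (the bulky, non-coordinating silyl ether should not draw the amide to H7), LiCl is lost to give the C8=C8a aryne 13, the alkoxide held beside C8a by the Z-alkene adds to it to leave the C8 aryllithium 14, and iodomethane alkylates that carbanion. The closest known reaction types are the base-induced benzyne cyclisation of tethered alkoxides to chromans and dihydrobenzofurans and the electrophilic trapping of aryllithiums formed by nucleophilic addition to LiTMP-generated arynes; their union as an O-cyclisation followed by C-methylation on a Z-allylic tertiary alkoxide is the untested part. The pyran ring closes in a 6-exo-dig mode by in-plane attack of oxygen on the aryne carbon that becomes part of the new ring. No stereocentre is created: the C2–O bond stays intact throughout, so C2 keeps the S configuration installed in step 3, and the Z-alkene of step 7 becomes the ring C3=C4 bond. Regioselectivity rests on the tether, which reaches only C8a (closure at C8 would demand a ring bridging meta positions), so the carbanion must appear on C8, where the methyl is needed. The step also requires the aryllithium to outlast proton return from tetramethylpiperidine, which is addressed by forming the alkoxide with n-BuLi (less free amine), by excess LiTMP and by a cold quench as soon as the aryne has been consumed.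

Step 9
Reactants: 15 triisopropyl({(2S)-2,5,8-trimethyl-2-[(4R,8R)-4,8,12-trimethyltridecyl]-2H-chromen-6-yl}oxy)silane
Product: 16 (2S)-2,5,8-trimethyl-2-[(4R,8R)-4,8,12-trimethyltridecyl]-2H-chromen-6-ol
Conditions: TBAF (1.2 equiv), AcOH (1.2 equiv), THF, 0 °C, argon
Reagents that add atoms: none
Why: Fluoride-induced cleavage of the aryl silyl ether, driven by the strong Si–F bond and buffered with acetic acid so that the oxidation-prone chromenol does not persist as its phenoxide; nothing else in the molecule is fluoride-labile.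

**Compound list**

1 | 3-bromo-2-methylphenol | Cc1c(O)cccc1Br | starting material
2 | 3-bromo-4-chloro-2-methylphenol | Cc1c(O)ccc(Cl)c1Br | intermediate
3 | (3-bromo-4-chloro-2-methylphenoxy)triisopropylsilane | Cc1c(O[Si](C(C)C)(C(C)C)C(C)C)ccc(Cl)c1Br | intermediate
4 | (E,7R,11R)-phytol | C/C(=C\CO)CCC[C@H](C)CCC[C@H](C)CCCC(C)C | starting material
5 | [(2S,3S)-3-methyl-3-[(4R,8R)-4,8,12-trimethyltridecyl]oxiran-2-yl]methanol | OC[C@@H]1O[C@@]1(C)CCC[C@H](C)CCC[C@H](C)CCCC(C)C | intermediate
6 | (2R,3S)-2-(chloromethyl)-3-methyl-3-[(4R,8R)-4,8,12-trimethyltridecyl]oxirane | ClC[C@@H]1O[C@@]1(C)CCC[C@H](C)CCC[C@H](C)CCCC(C)C | intermediate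
7 | lithium (3S,7R,11R)-1-chloro-3,7,11,15-tetramethylhexadec-1-en-3-olate (alkene geometry not defined) | ClC=C[C@@](C)(O[Li])CCC[C@H](C)CCC[C@H](C)CCCC(C)C | intermediate (not isolated)
8 | (3S,7R,11R)-3,7,11,15-tetramethylhexadec-1-yn-3-ol | C#C[C@@](C)(O)CCC[C@H](C)CCC[C@H](C)CCCC(C)C | intermediate
9 | (3S,7R,11R)-1-[6-chloro-2-methyl-3-(triisopropylsilyloxy)phenyl]-3,7,11,15-tetramethylhexadec-1-yn-3-ol | Cc1c(O[Si](C(C)C)(C(C)C)C(C)C)ccc(Cl)c1C#C[C@@](C)(O)CCC[C@H](C)CCC[C@H](C)CCCC(C)C | intermediate
10 | (1Z,3S,7R,11R)-1-[6-chloro-2-methyl-3-(triisopropylsilyloxy)phenyl]-3,7,11,15-tetramethylhexadec-1-en-3-ol | Cc1c(O[Si](C(C)C)(C(C)C)C(C)C)ccc(Cl)c1/C=C\[C@@](C)(O)CCC[C@H](C)CCC[C@H](C)CCCC(C)C | intermediate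
11 | iodomethane | CI | starting material
12 | lithium (1Z,3S,7R,11R)-1-[6-chloro-2-methyl-3-(triisopropylsilyloxy)phenyl]-3,7,11,15-tetramethylhexadec-1-en-3-olate | Cc1c(O[Si](C(C)C)(C(C)C)C(C)C)ccc(Cl)c1/C=C\[C@@](C)(O[Li])CCC[C@H](C)CCC[C@H](C)CCCC(C)C | intermediate (not isolated)
13 | lithium (1Z,3S,7R,11R)-1-[2-methyl-3-(triisopropylsilyloxy)-5,6-didehydrophenyl]-3,7,11,15-tetramethylhexadec-1-en-3-olate (the C8=C8a aryne) | CC1=C(/C=C\[C@@](C)(O[Li])CCC[C@H](C)CCC[C@H](C)CCCC(C)C)C#CC=C1O[Si](C(C)C)(C(C)C)C(C)C | intermediate (not isolated)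
14 | [(2S)-2,5-dimethyl-6-(triisopropylsilyloxy)-2-[(4R,8R)-4,8,12-trimethyltridecyl]-2H-chromen-8-yl]lithium | [Li]c1cc(O[Si](C(C)C)(C(C)C)C(C)C)c(C)c2c1O[C@@](C)(CCC[C@H](C)CCC[C@H](C)CCCC(C)C)C=C2 | intermediate (not isolated)
15 | triisopropyl({(2S)-2,5,8-trimethyl-2-[(4R,8R)-4,8,12-trimethyltridecyl]-2H-chromen-6-yl}oxy)silane | Cc1cc(O[Si](C(C)C)(C(C)C)C(C)C)c(C)c2c1O[C@@](C)(CCC[C@H](C)CCC[C@H](C)CCCC(C)C)C=C2 | intermediate
16 | (2S)-2,5,8-trimethyl-2-[(4R,8R)-4,8,12-trimethyltridecyl]-2H-chromen-6-ol | Cc1cc(O)c(C)c2c1O[C@@](C)(CCC[C@H](C)CCC[C@H](C)CCCC(C)C)C=C2 | target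

**Count**

Total steps: 9. Longest linear sequence: 7 steps (steps 3 to 9, from phytol).

**Steps most likely to fail**

Step 8. What may go wrong: protonation of the C8 aryllithium by tetramethylpiperidine before it is alkylated, or sluggish deprotonation ortho to chlorine so that the aryne forms only at temperatures where this proton return is fast. The fallback uses known chemistry only: the C8 methyl is placed on the arene first and the pyran ring is closed by palladium-catalysed C–O coupling instead of through an aryne. It sets out from 3. LiTMP in THF at −78 °C removes the hydrogen ortho to chlorine, and quenching with iodomethane 11 should give (3-bromo-4-chloro-2,5-dimethylphenoxy)triisopropylsilane F1. Sonogashira coupling of this bromide with 8 under the conditions of step 6 should give (3S,7R,11R)-1-[6-chloro-2,5-dimethyl-3-(triisopropylsilyloxy)phenyl]-3,7,11,15-tetramethylhexadec-1-yn-3-ol F2. Lindlar semi-hydrogenation as in step 7 should give (1Z,3S,7R,11R)-1-[6-chloro-2,5-dimethyl-3-(triisopropylsilyloxy)phenyl]-3,7,11,15-tetramethylhexadec-1-en-3-ol F3. Intramolecular Buchwald–Hartwig-type etherification of the tertiary alcohol onto the aryl chloride (Pd(OAc)2, 2-di-tert-butylphosphino-2',4',6'-triisopropylbiphenyl, Cs2CO3, toluene, 90 °C) then forms the O1–C8a bond without touching C2 and comes back to the route at 15.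

Step 6. What may go wrong: slow oxidative addition at the bromide flanked by methyl and chlorine, so that oxidative homocoupling of the alkynol or late insertion into the C–Cl bond competes. The fallback brings in the Z-alkene directly by Suzuki–Miyaura coupling, which also makes step 7 unnecessary. It sets out from 8. Rhodium-catalysed trans-hydroboration of the terminal alkyne with pinacolborane ([Rh(cod)Cl]2, P(i-Pr)3, Et3N, cyclohexane, rt) should give (1Z,3S,7R,11R)-3,7,11,15-tetramethyl-1-(4,4,5,5-tetramethyl-1,3,2-dioxaborolan-2-yl)hexadec-1-en-3-ol F4, which may sit partly as its cyclic borinate with the neighbouring hydroxyl. Coupling with 3 at the C–Br bond (Pd(OAc)2, 2-dicyclohexylphosphino-2',6'-dimethoxybiphenyl, K3PO4, THF/H2O, 60 °C), with retention of the alkene geometry, comes back to the route at 10.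

Step 1. What may go wrong: poor regioselectivity, with chlorination at C6 ortho to the hydroxyl beside the wanted attack at C4, which is crowded by the neighbouring bromine. The fallback reverses protection and halogenation so that the bulky silyl ether shields the ortho position. It sets out from 1. Silylation (TIPSCl, imidazole, DMF, rt) should give (3-bromo-2-methylphenoxy)triisopropylsilane F5, and chlorination with N-chlorosuccinimide in hexafluoroisopropanol, para to the silyloxy group, comes back to the route at 3.

**Further compounds**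

F1 | step 8 | (3-bromo-4-chloro-2,5-dimethylphenoxy)triisopropylsilane | Cc1c(O[Si](C(C)C)(C(C)C)C(C)C)cc(C)c(Cl)c1Br
F2 | step 8 | (3S,7R,11R)-1-[6-chloro-2,5-dimethyl-3-(triisopropylsilyloxy)phenyl]-3,7,11,15-tetramethylhexadec-1-yn-3-ol | Cc1c(O[Si](C(C)C)(C(C)C)C(C)C)cc(C)c(Cl)c1C#C[C@@](C)(O)CCC[C@H](C)CCC[C@H](C)CCCC(C)C
F3 | step 8 | (1Z,3S,7R,11R)-1-[6-chloro-2,5-dimethyl-3-(triisopropylsilyloxy)phenyl]-3,7,11,15-tetramethylhexadec-1-en-3-ol | Cc1c(O[Si](C(C)C)(C(C)C)C(C)C)cc(C)c(Cl)c1/C=C\[C@@](C)(O)CCC[C@H](C)CCC[C@H](C)CCCC(C)C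
F4 | step 6 | (1Z,3S,7R,11R)-3,7,11,15-tetramethyl-1-(4,4,5,5-tetramethyl-1,3,2-dioxaborolan-2-yl)hexadec-1-en-3-ol | CC1(C)OB(/C=C\[C@@](C)(O)CCC[C@H](C)CCC[C@H](C)CCCC(C)C)OC1(C)C
F5 | step 1 | (3-bromo-2-methylphenoxy)triisopropylsilane | Cc1c(O[Si](C(C)C)(C(C)C)C(C)C)cccc1Br
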